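**Plan**

- Retrosynthesis: the quinone goes back to its hydroquinone, then by carbon-for-oxygen exchange at C1 to a 4-hydroxybenzaldehyde and a resorcylate ester. The arene is cut at C1–C2 and C5–C6, the ynoate at its propargylic C–C bond, and the C30 chain in the middle into two farnesol-derived C15 halves.
- Enabling feature: with C1 the carbonyl between C2 (OMe) and C6 (chain) and C4 the other carbonyl, ring atoms C2–C3–C4–C5 carry oxygen at C2 and C4 like a 1,1-dimethoxy-3-siloxybutadiene. C1 and C6 map onto the two alkyne carbons of a 3-hexaprenylpropiolate, whose ester carbon at C1 is later replaced by oxygen.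
- Forward order: the chain is built first (C15 + C15 sulfone coupling, then propiolate attachment). The only ring then arises by [4+2] cycloaddition and aromatisation, followed by Dakin exchange and oxidation to the quinone.
- Stereochemistry: there are no stereocentres. Four E-alkenes come from (2E,6E)-farnesol, the fifth from E-selective SeO2 oxidation of a terminal methyl group, and no later step touches them.

Key step: step 13

Remarks: "all-E-hexaprenyl" means (2E,6E,10E,14E,18E)-3,7,11,15,19,23-hexamethyltetracosa-2,6,10,14,18,22-hexaen-1-yl. Commercial (2E,6E)-farnesol is assumed to be geometrically pure. The ynoate is named here as a heptacos-2-ynoate, which is what its structure requires.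

**Route**

Step 1
Reactants: 1 (2E,6E)-farnesol
Product: 2 (2E,6E)-farnesyl bromide
Conditions: PBr3 (0.4 equiv), pyridine (cat.), Et2O, −10 → 0 °C
Reagents that add atoms: phosphorus tribromide, BrP(Br)Br
Why: Conversion of a primary allylic alcohol into the bromide with PBr3 proceeds by SN2 displacement of the phosphite ester at low temperature, without allylic transposition or loss of E geometry.

Step 2
Reactants: 2 (2E,6E)-farnesyl bromide
Product: 3 (2E,6E)-farnesyl p-tolyl sulfone
Conditions: sodium p-toluenesulfinate, DMF, 20 °C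
Reagents that add atoms: sodium p-toluenesulfinate, Cc1ccc(cc1)S(=O)[O-].[Na+]
Why: S-alkylation of the sulfinate anion by the primary allylic bromide (sulfinate alkylation) should give the allylic sulfone needed as the nucleophilic C15 half.

Step 3
Reactants: 1 (2E,6E)-farnesol
Product: 4 benzyl (2E,6E)-farnesyl ether
Conditions: NaH, BnBr, n-Bu4NI (cat.), THF, 0 → 20 °C
Reagents that add atoms: benzyl bromide, BrCc1ccccc1
Why: Williamson ether synthesis protects the allylic alcohol as an ether that survives SeO2, the Appel conditions and the sulfonyl carbanion, and that falls off together with the sulfone in step 7.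

Step 4
Reactants: 4 benzyl (2E,6E)-farnesyl ether
Product: 5 (2E,6E,10E)-12-(benzyloxy)-2,6,10-trimethyldodeca-2,6,10-trien-1-ol
Conditions: SeO2 (cat.), t-BuOOH, salicylic acid (cat.), CH2Cl2, 20 °C
Reagents that add atoms: tert-butyl hydroperoxide, CC(C)(C)OO; selenium dioxide (catalytic oxygen carrier), O=[Se]=O
Why: Riley-type allylic oxidation (ene reaction, then [2,3]-sigmatropic shift) attacks the most electron-rich, least hindered terminal alkene at its E-methyl group, so the new trisubstituted alkene should be formed as the E isomer.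

Step 5
Reactants: 5 (2E,6E,10E)-12-(benzyloxy)-2,6,10-trimethyldodeca-2,6,10-trien-1-ol
Product: 6 benzyl (2E,6E,10E)-12-bromo-3,7,11-trimethyldodeca-2,6,10-trienyl ether
Conditions: CBr4, PPh3, CH2Cl2, 0 °C
Reagents that add atoms: carbon tetrabromide, BrC(Br)(Br)Br
Why: The Appel reaction turns the primary allylic alcohol into the bromide under neutral conditions that leave the benzyl ether and the alkene geometry untouched.

Step 6
Reactants: 3 (2E,6E)-farnesyl p-tolyl sulfone; 6 benzyl (2E,6E,10E)-12-bromo-3,7,11-trimethyldodeca-2,6,10-trienyl ether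
Product: 7 benzyl all-E-13-(p-tolylsulfonyl)hexaprenyl ether (racemic at C13)
Conditions: n-BuLi, THF/DMPU, −78 °C; then 6, −78 → −20 °C
Reagents that add atoms: none
Why: Alkylation of the α-sulfonyl carbanion with the primary allylic bromide (Julia-type sulfone coupling) forms the head-to-tail C12–C13 bond by SN2; the sulfone-bearing centre is formed racemic and is erased in step 7.

Step 7
Reactants: 7 benzyl all-E-13-(p-tolylsulfonyl)hexaprenyl ether
Product: 8 all-E-hexaprenol
Conditions: Li, EtNH2/THF, −78 °C; then NH4Cl
Reagents that add atoms: none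
Why: Dissolving-metal (Birch-type) reduction cleaves the allylic C–S bond and the benzylic C–O bond in one operation, and protonation of the allyl anion at the less substituted carbon should keep the trisubstituted E-alkene in place.

Step 8
Reactants: 8 all-E-hexaprenol
Product: 9 all-E-hexaprenyl bromide
Conditions: PBr3 (0.4 equiv), pyridine (cat.), Et2O, −10 → 0 °C
Reagents that add atoms: phosphorus tribromide, BrP(Br)Br
Why: The same low-temperature PBr3 bromination as in step 1, a standard operation on polyprenols, should give the primary allylic bromide without transposition.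

Step 9
Reactants: 9 all-E-hexaprenyl bromide; 10 methyl propiolate
Product: 11 methyl 3-(all-E-hexaprenyl)propiolate [methyl (5E,9E,13E,17E,21E)-6,10,14,18,22,26-hexamethylheptacosa-5,9,13,17,21,25-hexaen-2-ynoate]
Conditions: CuI (cat.), K2CO3, DMF, 20 °C
Reagents that add atoms: none
Why: Copper-catalysed allylation of a terminal alkyne: the copper acetylide formed with carbonate base substitutes the primary allylic bromide at its unhindered α carbon, giving the skipped enynoate without strong base.

Step 10
Reactants: 12 acetyl chloride; 13 1,1-dichloroethene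
Product: 15 4,4-dichlorobut-3-en-2-one, via 4,4,4-trichlorobutan-2-one 14 (not isolated)
Conditions: AlCl3, CH2Cl2, 0 → 20 °C; aqueous quench; then steam distillation
Reagents that add atoms: none
Why: Friedel–Crafts-type acylation of an alkene: the acylium ion adds to the CH2 terminus of dichloroethene, chloride captures the chlorine-stabilised cation, and loss of HCl on heating gives the conjugated dichloroenone.

Step 11
Reactants: 15 4,4-dichlorobut-3-en-2-one
Product: 16 4,4-dimethoxybut-3-en-2-one
Conditions: NaOMe (2.2 equiv), MeOH, 0 → 20 °C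
Reagents that add atoms: sodium methoxide, C[O-].[Na+]
Why: Two successive conjugate addition–elimination events (vinylic substitution at the β carbon of an enone) replace both chlorides by methoxide and give the acyl ketene acetal.

Step 12
Reactants: 16 4,4-dimethoxybut-3-en-2-one
Product: 17 1,1-dimethoxy-3-(trimethylsilyloxy)buta-1,3-diene
Conditions: Me3SiCl, Et3N, ZnCl2 (cat.), benzene, 40 °C
Reagents that add atoms: chlorotrimethylsilane, C[Si](C)(C)Cl
Why: Silyl enol ether formation at the only enolisable position, the methyl ketone, gives the cross-conjugated siloxydiene, which is distilled and used at once.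

Step 13
Reactants: 11 methyl 3-(all-E-hexaprenyl)propiolate; 17 1,1-dimethoxy-3-(trimethylsilyloxy)buta-1,3-diene
Product: 20 methyl 4-hydroxy-2-methoxy-6-(all-E-hexaprenyl)benzoate, via cyclohexadiene cycloadduct 18 (not isolated), via aryl trimethylsilyl ether 19 (not isolated)
Conditions: 17 (3 equiv), toluene, 120 °C, sealed tube; then PPTS (cat.), MeOH, 20 °C
Reagents that add atoms: none
Why: Normal-electron-demand Diels–Alder reaction: the doubly donor-activated diene 17, most nucleophilic at its CH2 terminus, adds in a concerted but strongly asynchronous way to ynoate 11, the CH2 terminus bonding to the alkyne carbon β to the ester (C5–C6) and the ketene-acetal carbon to the α carbon (C1–C2). The closest known reaction type is the cycloaddition–aromatisation of 1,1-dialkoxy-3-siloxybutadienes with acetylenic esters, which gives resorcylate monoethers. The single six-membered ring closes by intermolecular [4+2] cycloaddition with both ring bonds formed in one suprafacial event; the 1,4-cyclohexadiene 18 then aromatises by 1,4-elimination of methanol from the ketal carbon and the ring CH2, so exactly one methoxy group stays at C2, and acidic methanol cleaves aryl silyl ether 19 to the C4 phenol. No stereocentre is formed. The step needs regioselectivity only, and the matched polarisation of the two partners secures it by placing methoxy ortho and hydroxyl para to the ester, while the isolated trisubstituted alkenes of the chain are not dienophiles for this electron-rich diene.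

Step 14
Reactants: 20 methyl 4-hydroxy-2-methoxy-6-(all-E-hexaprenyl)benzoate
Product: 21 methyl 4-(tert-butyldimethylsilyloxy)-2-methoxy-6-(all-E-hexaprenyl)benzoate
Conditions: t-BuMe2SiCl, imidazole, DMF, 20 °C
Reagents that add atoms: tert-butyldimethylsilyl chloride, CC(C)(C)[Si](C)(C)Cl
Why: Phenol silylation masks the para hydroxyl so that the hydride reduction that follows cannot pass through a p-quinone methide and over-reduce the benzylic carbon.

Step 15
Reactants: 21 methyl 4-(tert-butyldimethylsilyloxy)-2-methoxy-6-(all-E-hexaprenyl)benzoate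
Product: 22 [4-(tert-butyldimethylsilyloxy)-2-methoxy-6-(all-E-hexaprenyl)phenyl]methanol
Conditions: i-Bu2AlH (3 equiv), toluene, −78 → 0 °C; aq. potassium sodium tartrate
Reagents that add atoms: none
Why: Hydride reduction of an ester to the primary alcohol with i-Bu2AlH tolerates the aryl silyl ether and the alkenes, and the neutral tartrate work-up protects the acid-sensitive electron-rich benzylic alcohol.

Step 16
Reactants: 22 [4-(tert-butyldimethylsilyloxy)-2-methoxy-6-(all-E-hexaprenyl)phenyl]methanol
Product: 23 4-(tert-butyldimethylsilyloxy)-2-methoxy-6-(all-E-hexaprenyl)benzaldehyde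
Conditions: MnO2 (activated, excess), CH2Cl2, 20 °C
Reagents that add atoms: none
Why: MnO2 oxidation is selective for benzylic alcohols and stops at the aldehyde without touching the chain alkenes or their allylic positions.

Step 17
Reactants: 23 4-(tert-butyldimethylsilyloxy)-2-methoxy-6-(all-E-hexaprenyl)benzaldehyde
Product: 26 2-methoxy-6-(all-E-hexaprenyl)benzene-1,4-diol, via free 4-hydroxybenzaldehyde 24 (not isolated), via aryl formate 25 (not isolated)
Conditions: aq. NaOH (3 equiv), 30% H2O2 (1.5 equiv), degassed THF/MeOH, 0 → 20 °C, Ar; acidic work-up under Ar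
Reagents that add atoms: hydrogen peroxide, OO
Why: Dakin oxidation: hydroxide first cleaves the activated aryl silyl ether to the para phenoxide 24, hydroperoxide adds to the formyl group, the electron-rich aryl group migrates to oxygen to give formate 25, and saponification gives the hydroquinone, while isolated alkenes are inert to alkaline peroxide.

Step 18
Reactants: 26 2-methoxy-6-(all-E-hexaprenyl)benzene-1,4-diol
Product: 27 2-methoxy-6-(all-E-hexaprenyl)-1,4-benzoquinone
Conditions: Ag2O, Na2SO4, Et2O, 20 °C
Reagents that add atoms: none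
Why: Two-electron oxidation of a hydroquinone to the p-quinone with Ag2O is mild, neutral and leaves the polyene chain unchanged.

**Compound list**

1 | (2E,6E)-farnesol | OC/C=C(\C)CC/C=C(\C)CCC=C(C)C | starting material
2 | (2E,6E)-farnesyl bromide | BrC/C=C(\C)CC/C=C(\C)CCC=C(C)C | intermediate
3 | (2E,6E)-farnesyl p-tolyl sulfone | Cc1ccc(cc1)S(=O)(=O)C/C=C(\C)CC/C=C(\C)CCC=C(C)C | intermediate
4 | benzyl (2E,6E)-farnesyl ether | C(OC/C=C(\C)CC/C=C(\C)CCC=C(C)C)c1ccccc1 | intermediate
5 | (2E,6E,10E)-12-(benzyloxy)-2,6,10-trimethyldodeca-2,6,10-trien-1-ol | C(OC/C=C(\C)CC/C=C(\C)CC/C=C(\C)CO)c1ccccc1 | intermediate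
6 | benzyl (2E,6E,10E)-12-bromo-3,7,11-trimethyldodeca-2,6,10-trienyl ether | C(OC/C=C(\C)CC/C=C(\C)CC/C=C(\C)CBr)c1ccccc1 | intermediate
7 | benzyl all-E-13-(p-tolylsulfonyl)hexaprenyl ether, racemic at C13 | c1ccccc1COC/C=C(\C)CC/C=C(\C)CC/C=C(\C)CC(S(=O)(=O)c1ccc(C)cc1)/C=C(\C)CC/C=C(\C)CCC=C(C)C | intermediate
8 | all-E-hexaprenol | OC/C=C(\C)CC/C=C(\C)CC/C=C(\C)CC/C=C(\C)CC/C=C(\C)CCC=C(C)C | intermediate
9 | all-E-hexaprenyl bromide | BrC/C=C(\C)CC/C=C(\C)CC/C=C(\C)CC/C=C(\C)CC/C=C(\C)CCC=C(C)C | intermediate
10 | methyl propiolate | C#CC(=O)OC | starting material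
11 | methyl 3-(all-E-hexaprenyl)propiolate | COC(=O)C#CC/C=C(\C)CC/C=C(\C)CC/C=C(\C)CC/C=C(\C)CC/C=C(\C)CCC=C(C)C | intermediate
12 | acetyl chloride | CC(=O)Cl | starting material
13 | 1,1-dichloroethene | C=C(Cl)Cl | starting material
14 | 4,4,4-trichlorobutan-2-one | CC(=O)CC(Cl)(Cl)Cl | intermediate (not isolated)
15 | 4,4-dichlorobut-3-en-2-one | CC(=O)C=C(Cl)Cl | intermediate
16 | 4,4-dimethoxybut-3-en-2-one | CC(=O)C=C(OC)OC | intermediate
17 | 1,1-dimethoxy-3-(trimethylsilyloxy)buta-1,3-diene | COC(OC)=CC(=C)O[Si](C)(C)C | intermediate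
18 | methyl 2-(all-E-hexaprenyl)-6,6-dimethoxy-4-(trimethylsilyloxy)cyclohexa-1,4-diene-1-carboxylate | COC(=O)C1=C(C/C=C(\C)CC/C=C(\C)CC/C=C(\C)CC/C=C(\C)CC/C=C(\C)CCC=C(C)C)CC(O[Si](C)(C)C)=CC1(OC)OC | intermediate (not isolated)
19 | methyl 2-methoxy-6-(all-E-hexaprenyl)-4-(trimethylsilyloxy)benzoate | COC(=O)c1c(OC)cc(O[Si](C)(C)C)cc1C/C=C(\C)CC/C=C(\C)CC/C=C(\C)CC/C=C(\C)CC/C=C(\C)CCC=C(C)C | intermediate (not isolated)
20 | methyl 4-hydroxy-2-methoxy-6-(all-E-hexaprenyl)benzoate | COC(=O)c1c(OC)cc(O)cc1C/C=C(\C)CC/C=C(\C)CC/C=C(\C)CC/C=C(\C)CC/C=C(\C)CCC=C(C)C | intermediate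
21 | methyl 4-(tert-butyldimethylsilyloxy)-2-methoxy-6-(all-E-hexaprenyl)benzoate | COC(=O)c1c(OC)cc(O[Si](C)(C)C(C)(C)C)cc1C/C=C(\C)CC/C=C(\C)CC/C=C(\C)CC/C=C(\C)CC/C=C(\C)CCC=C(C)C | intermediate
22 | [4-(tert-butyldimethylsilyloxy)-2-methoxy-6-(all-E-hexaprenyl)phenyl]methanol | OCc1c(OC)cc(O[Si](C)(C)C(C)(C)C)cc1C/C=C(\C)CC/C=C(\C)CC/C=C(\C)CC/C=C(\C)CC/C=C(\C)CCC=C(C)C | intermediate
23 | 4-(tert-butyldimethylsilyloxy)-2-methoxy-6-(all-E-hexaprenyl)benzaldehyde | O=Cc1c(OC)cc(O[Si](C)(C)C(C)(C)C)cc1C/C=C(\C)CC/C=C(\C)CC/C=C(\C)CC/C=C(\C)CC/C=C(\C)CCC=C(C)C | intermediate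
24 | 4-hydroxy-2-methoxy-6-(all-E-hexaprenyl)benzaldehyde (present as its sodium phenoxide) | O=Cc1c(OC)cc(O)cc1C/C=C(\C)CC/C=C(\C)CC/C=C(\C)CC/C=C(\C)CC/C=C(\C)CCC=C(C)C | intermediate (not isolated)
25 | 4-hydroxy-2-methoxy-6-(all-E-hexaprenyl)phenyl formate | O=COc1c(OC)cc(O)cc1C/C=C(\C)CC/C=C(\C)CC/C=C(\C)CC/C=C(\C)CC/C=C(\C)CCC=C(C)C | intermediate (not isolated)
26 | 2-methoxy-6-(all-E-hexaprenyl)benzene-1,4-diol | Oc1c(OC)cc(O)cc1C/C=C(\C)CC/C=C(\C)CC/C=C(\C)CC/C=C(\C)CC/C=C(\C)CCC=C(C)C | intermediate
27 | 2-methoxy-6-(all-E-hexaprenyl)-1,4-benzoquinone | COC1=CC(=O)C=C(C/C=C(\C)CC/C=C(\C)CC/C=C(\C)CC/C=C(\C)CC/C=C(\C)CCC=C(C)C)C1=O | target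

**Step count**

Total: 18 steps. Longest linear sequence: 13 steps (steps 3, 4, 5, 6, 7, 8, 9, 13, 14, 15, 16, 17, 18 from farnesol).

**Steps most likely to fail**

Step 13. The β-alkyl ynoate is a weak dienophile, so the heat-sensitive ketene-acetal diene may be lost to desilylation and oligomerisation before cycloaddition is complete. The fallback gives up ring construction and attaches the chain to a preformed arene; it sets out from 9 and comes back at 27. Commercial 5-bromovanillin (COc1cc(C=O)cc(Br)c1O) would be subjected to Dakin oxidation (H2O2, aq. NaOH) to give 2-bromo-6-methoxybenzene-1,4-diol F1. Double O-methylation (Me2SO4, K2CO3, acetone) would give 1-bromo-2,3,5-trimethoxybenzene F2. Bromine–lithium exchange (n-BuLi, THF, −78 °C) would give (2,3,5-trimethoxyphenyl)lithium F3, which with CuBr·SMe2 (cat.) should substitute bromide 9 at its primary carbon to give 1-(all-E-hexaprenyl)-2,3,5-trimethoxybenzene F4. Oxidative demethylation of the para-dimethoxy pair with (NH4)2Ce(NO3)6 in MeCN/H2O at 0 °C should then deliver 27.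

Step 9. Under carbonate base the doubly activated CH2 of the skipped enynoate may undergo prototropic shift to an allenoate or conjugated dienoate, and the copper acetylide may attack in the SN2′ sense. The fallback separates C–C bond formation from carboxylation; it sets out from 9 and comes back at 11. Ethynylmagnesium bromide with CuBr·SMe2 (cat.) in THF should give (4E,8E,12E,16E,20E)-5,9,13,17,21,25-hexamethylhexacosa-4,8,12,16,20,24-hexaen-1-yne F5. Deprotonation with n-BuLi at −78 °C and trapping with methyl chloroformate would then give 11.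

Step 17. Hydroperoxide addition to the di-ortho-substituted, phenoxide-deactivated formyl group may be slow, and the electron-rich hydroquinone may degrade in alkaline peroxide by oxidation to the quinone and nucleophilic epoxidation. The fallback removes the benzylic carbon as formaldehyde and forms the quinone directly; it sets out from 22 and comes back at 27. Desilylation (n-Bu4NF, AcOH, THF, 0 °C) would give 4-(hydroxymethyl)-3-methoxy-5-(all-E-hexaprenyl)phenol F6. Periodate oxidation of this p-hydroxybenzyl alcohol (NaIO4, aqueous THF, 0 °C) should expel the hydroxymethyl group and give 27.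

**Further compounds**

F1 | step 13 | 2-bromo-6-methoxybenzene-1,4-diol | COc1cc(O)cc(Br)c1O
F2 | step 13 | 1-bromo-2,3,5-trimethoxybenzene | COc1cc(OC)c(OC)c(Br)c1
F3 | step 13 | (2,3,5-trimethoxyphenyl)lithium | [Li]c1cc(OC)cc(OC)c1OC
F4 | step 13 | 1-(all-E-hexaprenyl)-2,3,5-trimethoxybenzene | COc1cc(OC)c(OC)c(C/C=C(\C)CC/C=C(\C)CC/C=C(\C)CC/C=C(\C)CC/C=C(\C)CCC=C(C)C)c1
F5 | step 9 | (4E,8E,12E,16E,20E)-5,9,13,17,21,25-hexamethylhexacosa-4,8,12,16,20,24-hexaen-1-yne | C#CC/C=C(\C)CC/C=C(\C)CC/C=C(\C)CC/C=C(\C)CC/C=C(\C)CCC=C(C)C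
F6 | step 17 | 4-(hydroxymethyl)-3-methoxy-5-(all-E-hexaprenyl)phenol | OCc1c(OC)cc(O)cc1C/C=C(\C)CC/C=C(\C)CC/C=C(\C)CC/C=C(\C)CC/C=C(\C)CCC=C(C)C
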